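**Retrosynthetic overview**
1. Target 11 ⇐ triol 10 by one hydrogenolysis (two O-benzyl groups and a transient C4 carbinol) ⇐ diester 9 by LiAlH4.
2. 9 ⇐ aldehyde 6 + diisopropyl fumarate 7 by a photoenolization/Diels–Alder reaction: ring B is closed through C4–C3 (together with C1–C2) and all four sp3 centres C1–C4 are set in one operation.
3. Enabling feature: C4 and C1 sit on the adjacent ring-A carbons C4a and C8a, so an ortho formyl (C4) / ortho diarylmethyl (C1–H) pair is a latent o-quinodimethane C4=C4a–C8a=C1. The C7 oxygen para to C4 later lets the C4 carbinol be removed.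
4. 6 ⇐ bromoaldehyde 2 + benzylzinc 5 (Negishi coupling, bond C8a–C1); 2 from aldehyde 1, 5 from alcohol 3 via chloride 4.
5. Ring order: rings A and C are bought as aromatics; ring B is the only ring formed (step 4).

Key step: step 4

The enantiomer of the TADDOLate on titanium that delivers the dienol to the Re,Re face of the fumarate is used in step 4.

Locants C1–C8a in names and text follow the tetralin numbering of the target (C1 = aryl-bearing carbon, C4 = benzylic CH2).

**Route**

Step 1
Reactants: 1 4-(benzyloxy)-3,5-dimethoxybenzaldehyde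
Product: 2 4-(benzyloxy)-2-bromo-3,5-dimethoxybenzaldehyde
Conditions: NBS (1.05 equiv), MeCN, 25 °C, dark
Reagents that add atoms: N-bromosuccinimide, O=C1CCC(=O)N1Br
Why: Electrophilic aromatic bromination; the two free ring positions of 1 are equivalent, each ortho to one methoxy group and para to the other, so a single monobromide should form while the aldehyde and the benzyl ether stay untouched.

Step 2
Reactants: 3 [4-(benzyloxy)-3-methoxyphenyl]methanol
Product: 4 1-(benzyloxy)-4-(chloromethyl)-2-methoxybenzene
Conditions: SOCl2 (1.2 equiv), DMF (cat.), CH2Cl2, 0 °C; used crude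
Reagents that add atoms: thionyl chloride, ClS(Cl)=O
Why: Chlorodehydroxylation of a benzylic alcohol through its chlorosulfite; the para-alkoxybenzyl chloride ionizes easily and is therefore carried on without chromatography.

Step 3
Reactants: 4 1-(benzyloxy)-4-(chloromethyl)-2-methoxybenzene; 2 4-(benzyloxy)-2-bromo-3,5-dimethoxybenzaldehyde
Product: 6 4-(benzyloxy)-2-[4-(benzyloxy)-3-methoxybenzyl]-3,5-dimethoxybenzaldehyde, via benzylzinc chloride 5 (not isolated)
Conditions: Zn dust (1.5 equiv), LiCl (1.5 equiv), THF, 25 °C; then 2, Pd(OAc)2 (2 mol %), SPhos (4 mol %), THF, 25 °C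
Reagents that add atoms: none
Why: LiCl-assisted zinc insertion into the benzylic chloride followed by a palladium-catalysed Negishi sp2–sp3 coupling forms the C8a–C1 bond; the SPhos catalyst should couple the doubly ortho-substituted bromide faster than the benzylzinc reagent adds to the hindered, electron-rich aldehyde.

Step 4
Reactants: 6 4-(benzyloxy)-2-[4-(benzyloxy)-3-methoxybenzyl]-3,5-dimethoxybenzaldehyde; 7 diisopropyl fumarate
Product: 9 diisopropyl (1S,2R,3S,4S)-7-(benzyloxy)-1-[4-(benzyloxy)-3-methoxyphenyl]-4-hydroxy-6,8-dimethoxy-1,2,3,4-tetrahydronaphthalene-2,3-dicarboxylate, via photoenol 8 (not isolated)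
Conditions: 7 (3 equiv), Ti(Oi-Pr)4 (2.0 equiv), TADDOL (2.2 equiv, enantiomer chosen for the 1S,2R,3S,4S configuration of 9), 4 Å MS, toluene, hν (366 nm), −20 °C; aq. NaHCO3
Reagents that add atoms: none
Why: n,π* excitation of the aldehyde of 6 and 1,5-hydrogen transfer from the doubly benzylic C1–H to oxygen should give the hydroxy-o-quinodimethane 8 (oxygen outside at C4, aryl outside at C1; drawn as the free dienol), which tetravalent titanium traps as its dienolate and which adds to the fumarate held on the same metal; the closest known reaction type is the titanium-mediated photoenolization/Diels–Alder reaction of electron-rich 2-alkylbenzaldehydes, enantioselective with TADDOL-type ligands. Ring B closes in a (4+2) mode, suprafacial on both partners and asynchronous: the oxygen-remote terminus C1 bonds to C2 first, and the C4–C3 bond, formed in a six-membered aldol-like titanium chelate, completes the ring. C2 and C3 come out trans because the E geometry of the fumarate is transferred stereospecifically; the C3 ester and O4 are cis because that ester carbonyl is bound endo to the titanium on O4; the C1 aryl is trans to the C2 ester, which is then necessarily exo, because the aryl group occupies the outside position of the dienol. The absolute configuration (addition to the Re,Re face of the fumarate) is controlled by the TADDOLate in Ti(Oi-Pr)2(TADDOLate). The step needs outside geometry at C1 (an inside aryl clashes with H–C4 and diverts to 6π closure onto ring C), endo binding at the oxygen end and one fumarate face; the weak C1–H bond, the absence of any other abstractable hydrogen ortho to the formyl group and the isopropyl esters (exchange with Ti(Oi-Pr)4 is degenerate) secure chemoselectivity.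

Step 5
Reactants: 9 diisopropyl (1S,2R,3S,4S)-7-(benzyloxy)-1-[4-(benzyloxy)-3-methoxyphenyl]-4-hydroxy-6,8-dimethoxy-1,2,3,4-tetrahydronaphthalene-2,3-dicarboxylate
Product: 10 (1S,2R,3R,4S)-7-(benzyloxy)-1-[4-(benzyloxy)-3-methoxyphenyl]-2,3-bis(hydroxymethyl)-6,8-dimethoxy-1,2,3,4-tetrahydronaphthalen-4-ol
Conditions: LiAlH4 (4 equiv), THF, 0 °C to 25 °C; aq. NaOH work-up
Reagents that add atoms: none
Why: Ester reduction with LiAlH4 should turn both isopropyl esters into the hydroxymethyl groups without touching C1–C4 or the benzyl ethers; the C4 carbinol is held as an aluminium alkoxide, which disfavours retro-aldol cleavage.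

Step 6
Reactants: 10 (1S,2R,3R,4S)-7-(benzyloxy)-1-[4-(benzyloxy)-3-methoxyphenyl]-2,3-bis(hydroxymethyl)-6,8-dimethoxy-1,2,3,4-tetrahydronaphthalen-4-ol
Product: 11 (+)-8-methoxyisolariciresinol, (1S,2R,3R)-1-(4-hydroxy-3-methoxyphenyl)-2,3-bis(hydroxymethyl)-6,8-dimethoxy-1,2,3,4-tetrahydronaphthalen-7-ol
Conditions: H2 (1 atm), 10% Pd/C, EtOH–AcOH (20:1), 25 °C
Reagents that add atoms: none
Why: Catalytic hydrogenolysis should cleave both O-benzyl ethers and reduce the C4 carbinol, which is then para to the free C7 phenol, to CH2, as para-hydroxybenzylic alcohols of lignans are known to be deoxygenated; C1, C2 and C3 are not involved.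

**Compound list**
1 | 4-(benzyloxy)-3,5-dimethoxybenzaldehyde | COc1cc(C=O)cc(OC)c1OCc1ccccc1 | starting material
2 | 4-(benzyloxy)-2-bromo-3,5-dimethoxybenzaldehyde | COc1cc(C=O)c(Br)c(OC)c1OCc1ccccc1 | intermediate
3 | [4-(benzyloxy)-3-methoxyphenyl]methanol | COc1cc(CO)ccc1OCc1ccccc1 | starting material
4 | 1-(benzyloxy)-4-(chloromethyl)-2-methoxybenzene | COc1cc(CCl)ccc1OCc1ccccc1 | intermediate
5 | [4-(benzyloxy)-3-methoxybenzyl]zinc chloride (not isolated) | COc1cc(C[Zn]Cl)ccc1OCc1ccccc1 | intermediate
6 | 4-(benzyloxy)-2-[4-(benzyloxy)-3-methoxybenzyl]-3,5-dimethoxybenzaldehyde | COc1cc(C=O)c(Cc2ccc(OCc3ccccc3)c(OC)c2)c(OC)c1OCc1ccccc1 | intermediate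
7 | diisopropyl fumarate | CC(C)OC(=O)/C=C/C(=O)OC(C)C | starting material
8 | photoenol of 6: hydroxy-o-quinodimethane C4=C4a–C8a=C1 with OH and aryl both outside (not isolated) | O/C=C1\C=C(OC)C(OCc2ccccc2)=C(OC)/C1=C\c1ccc(OCc2ccccc2)c(OC)c1 | intermediate
9 | diisopropyl (1S,2R,3S,4S)-7-(benzyloxy)-1-[4-(benzyloxy)-3-methoxyphenyl]-4-hydroxy-6,8-dimethoxy-1,2,3,4-tetrahydronaphthalene-2,3-dicarboxylate | COc1cc([C@H]2c3c(cc(OC)c(OCc4ccccc4)c3OC)[C@@H](O)[C@@H](C(=O)OC(C)C)[C@@H]2C(=O)OC(C)C)ccc1OCc1ccccc1 | intermediate
10 | (1S,2R,3R,4S)-7-(benzyloxy)-1-[4-(benzyloxy)-3-methoxyphenyl]-2,3-bis(hydroxymethyl)-6,8-dimethoxy-1,2,3,4-tetrahydronaphthalen-4-ol | COc1cc([C@H]2c3c(cc(OC)c(OCc4ccccc4)c3OC)[C@@H](O)[C@@H](CO)[C@@H]2CO)ccc1OCc1ccccc1 | intermediate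
11 | (+)-8-methoxyisolariciresinol, (1S,2R,3R)-1-(4-hydroxy-3-methoxyphenyl)-2,3-bis(hydroxymethyl)-6,8-dimethoxy-1,2,3,4-tetrahydronaphthalen-7-ol | COc1cc([C@H]2c3c(cc(OC)c(O)c3OC)C[C@@H](CO)[C@@H]2CO)ccc1O | target

**Step count and risks**

Total step count: 6. Longest linear sequence: 5 steps (steps 1, 3, 4, 5, 6; the branch through steps 2, 3, 4, 5, 6 is equally long).

Step 4 is the most likely to fail. The fumarate is held on titanium through one carbonyl only, so facial and endo control may be loose. The aryl group may leave the outside position of the dienol, because there it lies next to the C8 methoxy group, which would leak into the 1,2-cis series. Triplet energy transfer may isomerize the fumarate to the maleate, which would leak into the 2,3-cis series. The fallback replaces the chiral metal complex by a covalent auxiliary. It sets out from 6, which is irradiated (366 nm, toluene, achiral Ti(Oi-Pr)4) with commercial dimenthyl fumarate, used as whichever enantiomer delivers the (1S,2R,3S,4S)-adduct. The C2-symmetric auxiliary shields the same face at both alkene carbons and should give dimenthyl (1S,2R,3S,4S)-7-(benzyloxy)-1-[4-(benzyloxy)-3-methoxyphenyl]-4-hydroxy-6,8-dimethoxy-1,2,3,4-tetrahydronaphthalene-2,3-dicarboxylate F1, a diastereomer that can be purified by crystallization. LiAlH4 then cleaves both auxiliaries and the fallback comes back to the route at 10.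

Step 6 is the second risk. Once the benzyl ether on O7 is cleaved, the C4 carbinol can ionize to a quinone methide that tautomerizes to the 3,4-alkene before it is reduced, and hydrogenation of that alkene would scramble C3; the C–O hydrogenolysis may also stall at the tetraol. The fallback is a radical deoxygenation before the phenols are unmasked. It sets out from 9, whose C4 alcohol is converted with 1,1'-thiocarbonyldiimidazole into the 4-O-(imidazol-1-ylthiocarbonyl) derivative of 9 F2. Bu3SnH/AIBN (toluene, 90 °C, Barton–McCombie deoxygenation) reduces it through the C4 benzylic radical to diisopropyl (1S,2R,3R)-7-(benzyloxy)-1-[4-(benzyloxy)-3-methoxyphenyl]-6,8-dimethoxy-1,2,3,4-tetrahydronaphthalene-2,3-dicarboxylate F3. LiAlH4 gives the 7,4'-di-O-benzyl ether of the target F4, and hydrogenolysis of the two benzyl ethers alone (H2, 10% Pd/C, EtOH) comes back to the route at 11.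

Step 3 is the third risk. The benzylzinc reagent may add to the aldehyde of 2, zinc insertion into the electron-rich chloride may end in homocoupling, and oxidative addition at the doubly ortho-substituted bromide may be slow. The fallback uses carbonyl addition and ionic deoxygenation in place of cross-coupling. It sets out from 2, whose aldehyde is masked (ethylene glycol, TsOH, toluene, reflux) as 2-[4-(benzyloxy)-2-bromo-3,5-dimethoxyphenyl]-1,3-dioxolane F5. Bromine–lithium exchange (n-BuLi, THF, −78 °C) and addition to commercial 4-(benzyloxy)-3-methoxybenzaldehyde give the racemic diarylmethanol [4-(benzyloxy)-3-methoxyphenyl][3-(benzyloxy)-6-(1,3-dioxolan-2-yl)-2,4-dimethoxyphenyl]methanol F6. Et3SiH/TFA (CH2Cl2, −20 °C) reduces the doubly benzylic cation, aqueous acid frees the aldehyde, and the fallback comes back to the route at 6.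

**Further compounds**
F1 | step 4 | dimenthyl (1S,2R,3S,4S)-7-(benzyloxy)-1-[4-(benzyloxy)-3-methoxyphenyl]-4-hydroxy-6,8-dimethoxy-1,2,3,4-tetrahydronaphthalene-2,3-dicarboxylate (configuration of the menthyl groups not encoded in the SMILES) | COc1cc([C@H]2c3c(cc(OC)c(OCc4ccccc4)c3OC)[C@@H](O)[C@@H](C(=O)OC5CC(C)CCC5C(C)C)[C@@H]2C(=O)OC5CC(C)CCC5C(C)C)ccc1OCc1ccccc1
F2 | step 6 | 4-O-(imidazol-1-ylthiocarbonyl) derivative of 9 | COc1cc([C@H]2c3c(cc(OC)c(OCc4ccccc4)c3OC)[C@@H](OC(=S)n4ccnc4)[C@@H](C(=O)OC(C)C)[C@@H]2C(=O)OC(C)C)ccc1OCc1ccccc1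
F3 | step 6 | diisopropyl (1S,2R,3R)-7-(benzyloxy)-1-[4-(benzyloxy)-3-methoxyphenyl]-6,8-dimethoxy-1,2,3,4-tetrahydronaphthalene-2,3-dicarboxylate | COc1cc([C@H]2c3c(cc(OC)c(OCc4ccccc4)c3OC)C[C@@H](C(=O)OC(C)C)[C@@H]2C(=O)OC(C)C)ccc1OCc1ccccc1
F4 | step 6 | 7,4'-di-O-benzyl ether of the target, [(1S,2R,3R)-7-(benzyloxy)-1-[4-(benzyloxy)-3-methoxyphenyl]-6,8-dimethoxy-1,2,3,4-tetrahydronaphthalene-2,3-diyl]dimethanol | COc1cc([C@H]2c3c(cc(OC)c(OCc4ccccc4)c3OC)C[C@@H](CO)[C@@H]2CO)ccc1OCc1ccccc1
F5 | step 3 | 2-[4-(benzyloxy)-2-bromo-3,5-dimethoxyphenyl]-1,3-dioxolane | COc1cc(C2OCCO2)c(Br)c(OC)c1OCc1ccccc1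
F6 | step 3 | [4-(benzyloxy)-3-methoxyphenyl][3-(benzyloxy)-6-(1,3-dioxolan-2-yl)-2,4-dimethoxyphenyl]methanol (racemic; the carbinol centre is removed in the next operation) | COc1cc(C2OCCO2)c(C(O)c2ccc(OCc3ccccc3)c(OC)c2)c(OC)c1OCc1ccccc1
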